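**Retrosynthetic overview**
1. Target ⇐ late-stage C15 silyl ether cleavage, C14 CH2O-PMB → CHO, and the C8 methacrylate installed by Mitsunobu inversion of an 8-epi alcohol.
2. Ten-membered carbocycle (second ring) ⇐ ring-closing metathesis that forms the ring-cis C4=C5 alkene of an acyclic triene lactone.
3. C7–C8 bond and the α-methylene-γ-butyrolactone ⇐ zinc Barbier allylation of an (S)-α-methoxy aldehyde (C8–C10, C14, C1–C4, C15) with (R)-3-(bromomethyl)-5-vinylbutenolide (first ring, made before the union).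
4. Aldehyde ⇐ Z-vinyl iodide (from but-2-yne-1,4-diol and methallyl alcohol) + D-glycerate Weinreb amide; chelation-controlled reduction sets C9, periodate cleavage unmasks C8.
5. Bromobutenolide ⇐ acrolein + silyl propargyl ether: Sharpless kinetic resolution (C6), hydroalumination–iodination, carboxylation–lactonisation.

Assumption: positions are given in germacrane numbering (C6 lactone CH–O, C7 ring-fusion CH, C8 CH–O-ester, C9 CH–OMe, C14 the CHO carbon on C10, C15 the CH2OH carbon on C4); the SMILES is read as (6R,7S,8S,9S) with a trans-fused lactone and both ring alkenes cis within the ring.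

**Bromobutenolide**

Step 1
Reactants: 1 tert-butyldimethyl(prop-2-yn-1-yloxy)silane; 2 acrolein
Product: 4 rac-6-((tert-butyldimethylsilyl)oxy)hex-1-en-4-yn-3-ol, via lithium acetylide 3 (not isolated)
Conditions: n-BuLi, THF, −78 °C; then 2, −78 °C; aq NH4Cl
Reagents that add atoms: none
Why: 1,2-addition of a lithium acetylide to the enal (carbonyl alkynylation) is clean at −78 °C; the carbinol forms racemic and is resolved next.

Step 2
Reactants: 4 rac-6-((tert-butyldimethylsilyl)oxy)hex-1-en-4-yn-3-ol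
Product: 5 (R)-6-((tert-butyldimethylsilyl)oxy)hex-1-en-4-yn-3-ol
Conditions: Ti(OiPr)4 (0.2 equiv), D-(−)-diisopropyl tartrate (0.24 equiv), t-BuOOH (0.6 equiv), 4 Å molecular sieves, CH2Cl2, −20 °C, to about 55–60% conversion
Reagents that add atoms: none
Why: Sharpless kinetic resolution: with the D-tartrate the (S)-carbinol is epoxidised at its vinyl group and the slow (R)-enantiomer, which becomes C6, is recovered in high ee (maximum 50% yield).

Step 3
Reactants: 5 (R)-6-((tert-butyldimethylsilyl)oxy)hex-1-en-4-yn-3-ol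
Product: 7 (3R,4Z)-6-((tert-butyldimethylsilyl)oxy)-5-iodohexa-1,4-dien-3-ol, via cyclic alkenylaluminate 6 (not isolated)
Conditions: NaAlH2(OCH2CH2OMe)2, THF, 0 °C; then I2, THF, −78 °C
Reagents that add atoms: iodine, II
Why: Alkoxide-directed trans-hydroalumination of the propargylic alcohol puts aluminium on the distal alkyne carbon in a five-membered chelate, and iodinolysis with retention gives the Z-vinyl iodide with iodine cis to the carbinol carbon.

Step 4
Reactants: 7 (3R,4Z)-6-((tert-butyldimethylsilyl)oxy)-5-iodohexa-1,4-dien-3-ol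
Product: 10 (R)-3-(((tert-butyldimethylsilyl)oxy)methyl)-5-vinylfuran-2(5H)-one, via dilithio alkoxide vinyllithium 8 (not isolated), via hydroxy acid 9 (not isolated)
Conditions: t-BuLi (3.1 equiv), Et2O, −78 °C; CO2; then 1 M HCl to pH 2, 0 °C to rt
Reagents that add atoms: carbon dioxide, O=C=O
Why: Iodine–lithium exchange with retention, carboxylation and acid-induced lactonisation of the Z-γ-hydroxy acid build the butenolide without exposing the base-labile γ-vinyl stereocentre to base or to a palladium catalyst.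

Step 5
Reactants: 10 (R)-3-(((tert-butyldimethylsilyl)oxy)methyl)-5-vinylfuran-2(5H)-one
Product: 11 (R)-3-(hydroxymethyl)-5-vinylfuran-2(5H)-one
Conditions: 48% aq HF, MeCN, 0 °C
Reagents that add atoms: none
Why: Acidic fluoride desilylation of the primary silyl ether leaves the butenolide and its stereocentre untouched.

Step 6
Reactants: 11 (R)-3-(hydroxymethyl)-5-vinylfuran-2(5H)-one
Product: 12 (R)-3-(bromomethyl)-5-vinylfuran-2(5H)-one
Conditions: CBr4, PPh3, CH2Cl2, 0 °C
Reagents that add atoms: carbon tetrabromide, BrC(Br)(Br)Br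
Why: Appel bromination converts the primary allylic alcohol into the allylic bromide under neutral conditions.

**Aldehyde**

Step 7
Reactants: 13 but-2-yne-1,4-diol
Product: 14 4-((4-methoxybenzyl)oxy)but-2-yn-1-ol
Conditions: NaH (1 equiv), 13 (3 equiv), THF/DMF, 0 °C; 4-methoxybenzyl chloride (1 equiv), n-Bu4NI (cat.), rt
Reagents that add atoms: 4-methoxybenzyl chloride, COc1ccc(CCl)cc1
Why: Williamson etherification with the cheap diol in excess gives the mono-ether.

Step 8
Reactants: 14 4-((4-methoxybenzyl)oxy)but-2-yn-1-ol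
Product: 16 (Z)-3-iodo-4-((4-methoxybenzyl)oxy)but-2-en-1-ol, via cyclic alkenylaluminate 15 (not isolated)
Conditions: NaAlH2(OCH2CH2OMe)2, THF, 0 °C; then I2, THF, −78 °C
Reagents that add atoms: iodine, II
Why: The free hydroxyl directs trans-hydroalumination so that iodine ends up on the carbon bearing CH2O-PMB and cis to CH2OH, which fixes the C1=C10 geometry (C2 cis to the future C9).

Step 9
Reactants: 16 (Z)-3-iodo-4-((4-methoxybenzyl)oxy)but-2-en-1-ol
Product: 17 (Z)-1-(((4-bromo-2-iodobut-2-en-1-yl)oxy)methyl)-4-methoxybenzene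
Conditions: CBr4, PPh3, CH2Cl2, 0 °C
Reagents that add atoms: carbon tetrabromide, BrC(Br)(Br)Br
Why: Appel bromination gives the primary allylic bromide without touching the vinyl iodide.

Step 10
Reactants: 17 (Z)-1-(((4-bromo-2-iodobut-2-en-1-yl)oxy)methyl)-4-methoxybenzene; 18 2-methylprop-2-en-1-ol
Product: 20 (Z)-6-iodo-7-((4-methoxybenzyl)oxy)-2-methylenehept-5-en-1-ol, via dilithio methallyl alkoxide 19 (not isolated)
Conditions: 18, n-BuLi (2.1 equiv), TMEDA, Et2O, 0 °C to rt; then 17, THF, −78 °C; aq NH4Cl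
Reagents that add atoms: none
Why: C-alkylation of the methallyl alcohol dianion (its two allyl termini are equivalent) by SN2 at the primary allylic bromide forms the C2–C3 bond and leaves the vinyl iodide geometry intact.

Step 11
Reactants: 20 (Z)-6-iodo-7-((4-methoxybenzyl)oxy)-2-methylenehept-5-en-1-ol
Product: 21 (Z)-tert-butyl((6-iodo-7-((4-methoxybenzyl)oxy)-2-methylenehept-5-en-1-yl)oxy)diphenylsilane
Conditions: tert-butyl(chloro)diphenylsilane, imidazole, DMF, rt
Reagents that add atoms: tert-butyl(chloro)diphenylsilane, CC(C)(C)[Si](Cl)(c1ccccc1)c1ccccc1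
Why: Silylation of the primary alcohol gives an acid-stable C15 protecting group that is orthogonal to the PMB ether on C14.

Step 12
Reactants: 22 methyl (R)-2,2-dimethyl-1,3-dioxolane-4-carboxylate
Product: 23 (R)-N-methoxy-N,2,2-trimethyl-1,3-dioxolane-4-carboxamide
Conditions: MeNH(OMe)·HCl, i-PrMgCl, THF, −20 °C; aq NH4Cl
Reagents that add atoms: N,O-dimethylhydroxylamine hydrochloride, CNOC.Cl
Why: Aminolysis of the ester by the magnesium amide (Weinreb amide formation) proceeds at low temperature without epimerising the α-alkoxy centre.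

Step 13
Reactants: 21 (Z)-tert-butyl((6-iodo-7-((4-methoxybenzyl)oxy)-2-methylenehept-5-en-1-yl)oxy)diphenylsilane; 23 (R)-N-methoxy-N,2,2-trimethyl-1,3-dioxolane-4-carboxamide
Product: 25 (Z)-6-(((tert-butyldiphenylsilyl)oxy)methyl)-1-((R)-2,2-dimethyl-1,3-dioxolan-4-yl)-2-(((4-methoxybenzyl)oxy)methyl)hepta-2,6-dien-1-one, via vinyllithium 24 (not isolated)
Conditions: t-BuLi (2.1 equiv), Et2O, −78 °C; then 23, −78 to −40 °C; aq NH4Cl
Reagents that add atoms: none
Why: Iodine–lithium exchange keeps the alkene geometry and the Weinreb amide stops at the ketone (acyl substitution through a stable chelated tetrahedral adduct), forming the C9–C10 bond.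

Step 14
Reactants: 25 (Z)-6-(((tert-butyldiphenylsilyl)oxy)methyl)-1-((R)-2,2-dimethyl-1,3-dioxolan-4-yl)-2-(((4-methoxybenzyl)oxy)methyl)hepta-2,6-dien-1-one
Product: 26 (S,Z)-6-(((tert-butyldiphenylsilyl)oxy)methyl)-1-((R)-2,2-dimethyl-1,3-dioxolan-4-yl)-2-(((4-methoxybenzyl)oxy)methyl)hepta-2,6-dien-1-ol
Conditions: Zn(BH4)2, Et2O, −30 °C
Reagents that add atoms: none
Why: Chelation-controlled (Cram chelate) 1,2-reduction: zinc bridges the ketone and the α-oxygen of the dioxolane and hydride adds from the face away from the ring CH2, giving the anti (S)-carbinol that becomes C9 (minor diastereomer removed by chromatography).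

Step 15
Reactants: 26 (S,Z)-6-(((tert-butyldiphenylsilyl)oxy)methyl)-1-((R)-2,2-dimethyl-1,3-dioxolan-4-yl)-2-(((4-methoxybenzyl)oxy)methyl)hepta-2,6-dien-1-ol
Product: 27 (R)-4-((S,Z)-6-(((tert-butyldiphenylsilyl)oxy)methyl)-1-methoxy-2-(((4-methoxybenzyl)oxy)methyl)hepta-2,6-dien-1-yl)-2,2-dimethyl-1,3-dioxolane
Conditions: NaH, MeI, THF, 0 °C to rt
Reagents that add atoms: iodomethane, CI
Why: Williamson methylation installs the C9 methyl ether without touching the stereocentre.

Step 16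
Reactants: 27 (R)-4-((S,Z)-6-(((tert-butyldiphenylsilyl)oxy)methyl)-1-methoxy-2-(((4-methoxybenzyl)oxy)methyl)hepta-2,6-dien-1-yl)-2,2-dimethyl-1,3-dioxolane
Product: 28 (2R,3S,Z)-8-(((tert-butyldiphenylsilyl)oxy)methyl)-3-methoxy-4-(((4-methoxybenzyl)oxy)methyl)nona-4,8-diene-1,2-diol
Conditions: AcOH/H2O (4:1), 40 °C
Reagents that add atoms: none
Why: Acid hydrolysis of the terminal acetonide; the PMB ether, the silyl ether and the allylic methyl ether are stable to aqueous acetic acid.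

Step 17
Reactants: 28 (2R,3S,Z)-8-(((tert-butyldiphenylsilyl)oxy)methyl)-3-methoxy-4-(((4-methoxybenzyl)oxy)methyl)nona-4,8-diene-1,2-diol
Product: 29 (S,Z)-7-(((tert-butyldiphenylsilyl)oxy)methyl)-2-methoxy-3-(((4-methoxybenzyl)oxy)methyl)octa-3,7-dienal
Conditions: NaIO4, THF/H2O, 0 °C; extracted and used at once
Reagents that add atoms: none
Why: Periodate glycol cleavage unmasks the C8 aldehyde under neutral conditions, so the α-methoxy β,γ-unsaturated aldehyde is neither epimerised nor conjugated.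

**Union and endgame**

Step 18
Reactants: 12 (R)-3-(bromomethyl)-5-vinylfuran-2(5H)-one; 29 (S,Z)-7-(((tert-butyldiphenylsilyl)oxy)methyl)-2-methoxy-3-(((4-methoxybenzyl)oxy)methyl)octa-3,7-dienal
Product: 31 (4R,5R)-4-((1R,2S,Z)-7-(((tert-butyldiphenylsilyl)oxy)methyl)-1-hydroxy-2-methoxy-3-(((4-methoxybenzyl)oxy)methyl)octa-3,7-dien-1-yl)-3-methylene-5-vinyldihydrofuran-2(3H)-one, via allylzinc bromide 30 (not isolated)
Conditions: Zn dust, THF/sat. aq NH4Cl (2:1), 0 °C to rt
Reagents that add atoms: none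
Why: Zinc Barbier carbonyl allylation through a closed six-membered transition state: the allylzinc reacts at its γ-carbon (C7) on the face anti to the C6 vinyl group (trans lactone), the ring-fixed allyl geometry with the aldehyde substituent equatorial gives the 8R carbinol, and this is also the Felkin–Anh product of the (S)-α-methoxy aldehyde (matched pair).

Step 19
Reactants: 31 (4R,5R)-4-((1R,2S,Z)-7-(((tert-butyldiphenylsilyl)oxy)methyl)-1-hydroxy-2-methoxy-3-(((4-methoxybenzyl)oxy)methyl)octa-3,7-dien-1-yl)-3-methylene-5-vinyldihydrofuran-2(3H)-one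
Product: 32 (3aR,4R,5S,6Z,10E,11aR)-10-(((tert-butyldiphenylsilyl)oxy)methyl)-4-hydroxy-5-methoxy-6-(((4-methoxybenzyl)oxy)methyl)-3-methylene-3a,4,5,8,9,11a-hexahydrocyclodeca[b]furan-2(3H)-one
Conditions: second-generation Grubbs catalyst RuCl2(=CHPh)(H2IMes)(PCy3) (15 mol %, in portions), toluene, 1 mM, 80 °C
Reagents that add atoms: none
Why: Ring-closing metathesis between the C5 vinyl group and the 1,1-disubstituted C4 alkene closes the ten-membered ring, and the new trisubstituted alkene forms ring-cis because a trans alkene is too strained in a cyclodeca-1,5-diene that already holds a cis alkene; it is run before esterification so that no methacrylate can compete by closing a seven-membered lactone onto the vinyl group.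

Step 20
Reactants: 32 (3aR,4R,5S,6Z,10E,11aR)-10-(((tert-butyldiphenylsilyl)oxy)methyl)-4-hydroxy-5-methoxy-6-(((4-methoxybenzyl)oxy)methyl)-3-methylene-3a,4,5,8,9,11a-hexahydrocyclodeca[b]furan-2(3H)-one; 33 methacrylic acid
Product: 34 (3aS,4S,5S,6Z,10E,11aR)-10-(((tert-butyldiphenylsilyl)oxy)methyl)-5-methoxy-6-(((4-methoxybenzyl)oxy)methyl)-3-methylene-2-oxo-2,3,3a,4,5,8,9,11a-octahydrocyclodeca[b]furan-4-yl methacrylate
Conditions: PPh3, DIAD, toluene, 0 °C (betaine formed first); then 33 and 32, 0 °C to rt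
Reagents that add atoms: none
Why: Mitsunobu esterification: the carboxylate displaces the oxyphosphonium group by SN2 with inversion, turning the 8R alcohol into the 8S (8β) methacrylate of the target, now trans to the C9 methoxy group.

Step 21
Reactants: 34 (3aS,4S,5S,6Z,10E,11aR)-10-(((tert-butyldiphenylsilyl)oxy)methyl)-5-methoxy-6-(((4-methoxybenzyl)oxy)methyl)-3-methylene-2-oxo-2,3,3a,4,5,8,9,11a-octahydrocyclodeca[b]furan-4-yl methacrylate
Product: 35 (3aS,4S,5S,6Z,10E,11aR)-10-(((tert-butyldiphenylsilyl)oxy)methyl)-6-(hydroxymethyl)-5-methoxy-3-methylene-2-oxo-2,3,3a,4,5,8,9,11a-octahydrocyclodeca[b]furan-4-yl methacrylate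
Conditions: DDQ, CH2Cl2/aq NaH2PO4–Na2HPO4 buffer (pH 7), 0 °C
Reagents that add atoms: none
Why: Oxidative PMB ether cleavage frees only the C14 allylic alcohol; esters, the silyl ether and the alkenes are inert to DDQ under buffered conditions.

Step 22
Reactants: 35 (3aS,4S,5S,6Z,10E,11aR)-10-(((tert-butyldiphenylsilyl)oxy)methyl)-6-(hydroxymethyl)-5-methoxy-3-methylene-2-oxo-2,3,3a,4,5,8,9,11a-octahydrocyclodeca[b]furan-4-yl methacrylate
Product: 36 (3aS,4S,5S,6E,10E,11aR)-10-(((tert-butyldiphenylsilyl)oxy)methyl)-6-formyl-5-methoxy-3-methylene-2-oxo-2,3,3a,4,5,8,9,11a-octahydrocyclodeca[b]furan-4-yl methacrylate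
Conditions: MnO2 (excess), CH2Cl2, rt
Reagents that add atoms: none
Why: Allylic oxidation with MnO2 gives the enal without base, so the alkene geometry is kept (the E label only reflects the new CHO priority).

Step 23
Reactants: 36 (3aS,4S,5S,6E,10E,11aR)-10-(((tert-butyldiphenylsilyl)oxy)methyl)-6-formyl-5-methoxy-3-methylene-2-oxo-2,3,3a,4,5,8,9,11a-octahydrocyclodeca[b]furan-4-yl methacrylate
Product: 37 (3aS,4S,5S,6E,10E,11aR)-6-formyl-10-(hydroxymethyl)-5-methoxy-3-methylene-2-oxo-2,3,3a,4,5,8,9,11a-octahydrocyclodeca[b]furan-4-yl methacrylate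
Conditions: HF·pyridine, THF/pyridine, 0 °C to rt
Reagents that add atoms: none
Why: Buffered fluoride desilylation frees the C15 alcohol without a basic step that could trigger conjugate addition, acyl migration or translactonisation.

**Compound list**
1 | tert-butyldimethyl(prop-2-yn-1-yloxy)silane | C#CCO[Si](C)(C)C(C)(C)C | starting material
2 | acrolein (prop-2-enal) | C=CC=O | starting material
3 | lithium acetylide of 1 (not isolated) | [Li]C#CCO[Si](C)(C)C(C)(C)C | intermediate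
4 | rac-6-((tert-butyldimethylsilyl)oxy)hex-1-en-4-yn-3-ol | C=CC(O)C#CCO[Si](C)(C)C(C)(C)C | intermediate
5 | (R)-6-((tert-butyldimethylsilyl)oxy)hex-1-en-4-yn-3-ol | C=C[C@@H](O)C#CCO[Si](C)(C)C(C)(C)C | intermediate
6 | sodium cyclic alkenylaluminate from 5, five-membered C–Al–O chelate (not isolated) | [Na+].C=C[C@H]1O[Al-](OCCOC)(OCCOC)C(CO[Si](C)(C)C(C)(C)C)=C1 | intermediate
7 | (3R,4Z)-6-((tert-butyldimethylsilyl)oxy)-5-iodohexa-1,4-dien-3-ol | C=C[C@@H](O)/C=C(\I)CO[Si](C)(C)C(C)(C)C | intermediate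
8 | dilithio alkoxide vinyllithium from 7 (not isolated) | C=C[C@@H](O[Li])/C=C(\[Li])CO[Si](C)(C)C(C)(C)C | intermediate
9 | (2Z,4R)-2-(((tert-butyldimethylsilyl)oxy)methyl)-4-hydroxyhexa-2,5-dienoic acid, formed as its dilithium salt (not isolated) | C=C[C@@H](O)/C=C(/CO[Si](C)(C)C(C)(C)C)C(=O)O | intermediate
10 | (R)-3-(((tert-butyldimethylsilyl)oxy)methyl)-5-vinylfuran-2(5H)-one | C=C[C@H]1OC(=O)C(CO[Si](C)(C)C(C)(C)C)=C1 | intermediate
11 | (R)-3-(hydroxymethyl)-5-vinylfuran-2(5H)-one | C=C[C@H]1OC(=O)C(CO)=C1 | intermediate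
12 | (R)-3-(bromomethyl)-5-vinylfuran-2(5H)-one | C=C[C@H]1OC(=O)C(CBr)=C1 | intermediate
13 | but-2-yne-1,4-diol | OCC#CCO | starting material
14 | 4-((4-methoxybenzyl)oxy)but-2-yn-1-ol | COc1ccc(COCC#CCO)cc1 | intermediate
15 | sodium cyclic alkenylaluminate from 14 (not isolated) | [Na+].COCCO[Al-]1(OCCOC)OCC=C1COCc1ccc(OC)cc1 | intermediate
16 | (Z)-3-iodo-4-((4-methoxybenzyl)oxy)but-2-en-1-ol | OC/C=C(\I)COCc1ccc(OC)cc1 | intermediate
17 | (Z)-1-(((4-bromo-2-iodobut-2-en-1-yl)oxy)methyl)-4-methoxybenzene | BrC/C=C(\I)COCc1ccc(OC)cc1 | intermediate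
18 | 2-methylprop-2-en-1-ol (methallyl alcohol) | C=C(C)CO | starting material
19 | dilithio methallyl alkoxide, C,O-dianion of 18 (not isolated) | [Li]CC(=C)CO[Li] | intermediate
20 | (Z)-6-iodo-7-((4-methoxybenzyl)oxy)-2-methylenehept-5-en-1-ol | C=C(CO)CC/C=C(\I)COCc1ccc(OC)cc1 | intermediate
21 | (Z)-tert-butyl((6-iodo-7-((4-methoxybenzyl)oxy)-2-methylenehept-5-en-1-yl)oxy)diphenylsilane | C=C(CO[Si](c1ccccc1)(c1ccccc1)C(C)(C)C)CC/C=C(\I)COCc1ccc(OC)cc1 | intermediate
22 | methyl (R)-2,2-dimethyl-1,3-dioxolane-4-carboxylate | COC(=O)[C@H]1COC(C)(C)O1 | starting material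
23 | (R)-N-methoxy-N,2,2-trimethyl-1,3-dioxolane-4-carboxamide | CON(C)C(=O)[C@H]1COC(C)(C)O1 | intermediate
24 | vinyllithium from 21 (not isolated) | C=C(CO[Si](c1ccccc1)(c1ccccc1)C(C)(C)C)CC/C=C(\[Li])COCc1ccc(OC)cc1 | intermediate
25 | (Z)-6-(((tert-butyldiphenylsilyl)oxy)methyl)-1-((R)-2,2-dimethyl-1,3-dioxolan-4-yl)-2-(((4-methoxybenzyl)oxy)methyl)hepta-2,6-dien-1-one | C=C(CO[Si](c1ccccc1)(c1ccccc1)C(C)(C)C)CC/C=C(/COCc1ccc(OC)cc1)C(=O)[C@H]1COC(C)(C)O1 | intermediate
26 | (S,Z)-6-(((tert-butyldiphenylsilyl)oxy)methyl)-1-((R)-2,2-dimethyl-1,3-dioxolan-4-yl)-2-(((4-methoxybenzyl)oxy)methyl)hepta-2,6-dien-1-ol | C=C(CO[Si](c1ccccc1)(c1ccccc1)C(C)(C)C)CC/C=C(/COCc1ccc(OC)cc1)[C@H](O)[C@H]1COC(C)(C)O1 | intermediate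
27 | (R)-4-((S,Z)-6-(((tert-butyldiphenylsilyl)oxy)methyl)-1-methoxy-2-(((4-methoxybenzyl)oxy)methyl)hepta-2,6-dien-1-yl)-2,2-dimethyl-1,3-dioxolane | C=C(CO[Si](c1ccccc1)(c1ccccc1)C(C)(C)C)CC/C=C(/COCc1ccc(OC)cc1)[C@H](OC)[C@H]1COC(C)(C)O1 | intermediate
28 | (2R,3S,Z)-8-(((tert-butyldiphenylsilyl)oxy)methyl)-3-methoxy-4-(((4-methoxybenzyl)oxy)methyl)nona-4,8-diene-1,2-diol | C=C(CO[Si](c1ccccc1)(c1ccccc1)C(C)(C)C)CC/C=C(/COCc1ccc(OC)cc1)[C@H](OC)[C@H](O)CO | intermediate
29 | (S,Z)-7-(((tert-butyldiphenylsilyl)oxy)methyl)-2-methoxy-3-(((4-methoxybenzyl)oxy)methyl)octa-3,7-dienal | C=C(CO[Si](c1ccccc1)(c1ccccc1)C(C)(C)C)CC/C=C(/COCc1ccc(OC)cc1)[C@H](OC)C=O | intermediate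
30 | allylzinc bromide from 12 (not isolated) | C=C[C@H]1OC(=O)C(C[Zn]Br)=C1 | intermediate
31 | (4R,5R)-4-((1R,2S,Z)-7-(((tert-butyldiphenylsilyl)oxy)methyl)-1-hydroxy-2-methoxy-3-(((4-methoxybenzyl)oxy)methyl)octa-3,7-dien-1-yl)-3-methylene-5-vinyldihydrofuran-2(3H)-one; Barbier adduct, 8R alcohol | C=C[C@H]1OC(=O)C(=C)[C@@H]1[C@@H](O)[C@@H](OC)/C(COCc1ccc(OC)cc1)=C\CCC(=C)CO[Si](c1ccccc1)(c1ccccc1)C(C)(C)C | intermediate
32 | (3aR,4R,5S,6Z,10E,11aR)-10-(((tert-butyldiphenylsilyl)oxy)methyl)-4-hydroxy-5-methoxy-6-(((4-methoxybenzyl)oxy)methyl)-3-methylene-3a,4,5,8,9,11a-hexahydrocyclodeca[b]furan-2(3H)-one; 8-epi macrocyclic alcohol, both ring alkenes ring-cis | O[C@@H]1[C@H]2C(=C)C(=O)O[C@@H]2/C=C(/CO[Si](c3ccccc3)(c3ccccc3)C(C)(C)C)CC/C=C(/COCc3ccc(OC)cc3)[C@@H]1OC | intermediate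
33 | methacrylic acid | C=C(C)C(=O)O | starting material
34 | (3aS,4S,5S,6Z,10E,11aR)-10-(((tert-butyldiphenylsilyl)oxy)methyl)-5-methoxy-6-(((4-methoxybenzyl)oxy)methyl)-3-methylene-2-oxo-2,3,3a,4,5,8,9,11a-octahydrocyclodeca[b]furan-4-yl methacrylate | C=C(C)C(=O)O[C@H]1[C@H]2C(=C)C(=O)O[C@@H]2/C=C(/CO[Si](c3ccccc3)(c3ccccc3)C(C)(C)C)CC/C=C(/COCc3ccc(OC)cc3)[C@@H]1OC | intermediate
35 | (3aS,4S,5S,6Z,10E,11aR)-10-(((tert-butyldiphenylsilyl)oxy)methyl)-6-(hydroxymethyl)-5-methoxy-3-methylene-2-oxo-2,3,3a,4,5,8,9,11a-octahydrocyclodeca[b]furan-4-yl methacrylate | C=C(C)C(=O)O[C@H]1[C@H]2C(=C)C(=O)O[C@@H]2/C=C(/CO[Si](c3ccccc3)(c3ccccc3)C(C)(C)C)CC/C=C(/CO)[C@@H]1OC | intermediate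
36 | (3aS,4S,5S,6E,10E,11aR)-10-(((tert-butyldiphenylsilyl)oxy)methyl)-6-formyl-5-methoxy-3-methylene-2-oxo-2,3,3a,4,5,8,9,11a-octahydrocyclodeca[b]furan-4-yl methacrylate | C=C(C)C(=O)O[C@H]1[C@H]2C(=C)C(=O)O[C@@H]2/C=C(/CO[Si](c3ccccc3)(c3ccccc3)C(C)(C)C)CC/C=C(/C=O)[C@@H]1OC | intermediate
37 | (3aS,4S,5S,6E,10E,11aR)-6-formyl-10-(hydroxymethyl)-5-methoxy-3-methylene-2-oxo-2,3,3a,4,5,8,9,11a-octahydrocyclodeca[b]furan-4-yl methacrylate (CNP0114830.1) | C=C(C)C(=O)O[C@H]1[C@H]2C(=C)C(=O)O[C@@H]2/C=C(/CO)CC/C=C(/C=O)[C@@H]1OC | target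

**Totals**
Total step count: 23. Longest linear sequence: 16 steps (steps 7–11, 13–17, 18–23, from but-2-yne-1,4-diol).

**Three steps most likely to fail, each with a fallback**

Step 18 (Barbier union). The closed transition state and the Felkin–Anh preference of the aldehyde are predicted to agree. Zinc chelation by the α-methoxy group in the aqueous medium could still erode the C8 selectivity, and the aldehyde may hydrate or epimerise in water. The fallback sets out from bromide 12: Pd2(dba)3-catalysed borylation with B2pin2 in toluene at rt gives the isolable allylboronate (R)-3-((4,4,5,5-tetramethyl-1,3,2-dioxaborolan-2-yl)methyl)-5-vinylfuran-2(5H)-one F1. This is combined with aldehyde 29 in dry toluene at 40–60 °C (catalytic Sc(OTf)3 at 0 °C if it is slow). The non-aqueous, non-chelating allylboration goes through the same chair, anti to the vinyl group, and hydrolytic work-up comes back to the route at 31.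

Step 19 (ring-closing metathesis). A ten-membered ring closing onto a 1,1-disubstituted alkene that carries a bulky silyloxymethyl group may be slow and give dimers. The fallback sets out from 31: HF·pyridine in THF removes the silyl group to give (4R,5R)-4-((1R,2S,Z)-1-hydroxy-7-(hydroxymethyl)-2-methoxy-3-(((4-methoxybenzyl)oxy)methyl)octa-3,7-dien-1-yl)-3-methylene-5-vinyldihydrofuran-2(3H)-one F2. Its free allylic hydroxyl and smaller substituent favour loading of the ruthenium carbene, and ring closure under the same high-dilution conditions gives the macrocyclic diol (3aR,4R,5S,6Z,10E,11aR)-4-hydroxy-10-(hydroxymethyl)-5-methoxy-6-(((4-methoxybenzyl)oxy)methyl)-3-methylene-3a,4,5,8,9,11a-hexahydrocyclodeca[b]furan-2(3H)-one F3. Selective silylation of the primary hydroxyl (tert-butyl(chloro)diphenylsilane, imidazole, CH2Cl2, 0 °C) comes back to the route at 32.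

Step 20 (Mitsunobu inversion). The C8 carbinol is flanked by two substituted ring carbons, so the oxyphosphonium may form poorly, or elimination or acylation with retention may compete. The fallback sets out from 32: Tf2O and pyridine in CH2Cl2 at −30 °C give the sulfonate (3aS,4R,5S,6Z,10E,11aR)-10-(((tert-butyldiphenylsilyl)oxy)methyl)-5-methoxy-6-(((4-methoxybenzyl)oxy)methyl)-3-methylene-2-oxo-2,3,3a,4,5,8,9,11a-octahydrocyclodeca[b]furan-4-yl trifluoromethanesulfonate F4. Displacement with caesium methacrylate (CsO2CC(Me)=CH2, 18-crown-6, toluene, rt) is an SN2 carboxylate inversion of a pre-formed leaving group and comes back to the route at 34.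

Further compounds
F1 | step 18 | (R)-3-((4,4,5,5-tetramethyl-1,3,2-dioxaborolan-2-yl)methyl)-5-vinylfuran-2(5H)-one | C=C[C@H]1OC(=O)C(CB2OC(C)(C)C(C)(C)O2)=C1
F2 | step 19 | (4R,5R)-4-((1R,2S,Z)-1-hydroxy-7-(hydroxymethyl)-2-methoxy-3-(((4-methoxybenzyl)oxy)methyl)octa-3,7-dien-1-yl)-3-methylene-5-vinyldihydrofuran-2(3H)-one | C=C[C@H]1OC(=O)C(=C)[C@@H]1[C@@H](O)[C@@H](OC)/C(COCc1ccc(OC)cc1)=C\CCC(=C)CO
F3 | step 19 | (3aR,4R,5S,6Z,10E,11aR)-4-hydroxy-10-(hydroxymethyl)-5-methoxy-6-(((4-methoxybenzyl)oxy)methyl)-3-methylene-3a,4,5,8,9,11a-hexahydrocyclodeca[b]furan-2(3H)-one | O[C@@H]1[C@H]2C(=C)C(=O)O[C@@H]2/C=C(/CO)CC/C=C(/COCc3ccc(OC)cc3)[C@@H]1OC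
F4 | step 20 | (3aS,4R,5S,6Z,10E,11aR)-10-(((tert-butyldiphenylsilyl)oxy)methyl)-5-methoxy-6-(((4-methoxybenzyl)oxy)methyl)-3-methylene-2-oxo-2,3,3a,4,5,8,9,11a-octahydrocyclodeca[b]furan-4-yl trifluoromethanesulfonate | O=S(=O)(O[C@@H]1[C@H]2C(=C)C(=O)O[C@@H]2/C=C(/CO[Si](c3ccccc3)(c3ccccc3)C(C)(C)C)CC/C=C(/COCc3ccc(OC)cc3)[C@@H]1OC)C(F)(F)F
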